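**Plan**
- Cuts, in retrosynthetic order: (1) the acyl C–C bond at ring C-2; (2) the ring bond C-5–C-6, between the enol carbon next to the CH2 arm and the quaternary carbon, which turns the carbocycle into an isomeric 4-alkoxy-2-pyranone; (3) the C–CH3 bond of the carbinol, the pyranone C-3–CH2 bond, the C–isopropenyl bond and the two lateral C–C bonds of the pyranone side chain.
- Forward: the pyranone ring is bought and alkylated twice at its methyl group; cyclopentenone becomes a trans-2,3-disubstituted cyclopentanone and is joined to the pyranone by Michael addition; methyl addition gives the cyclopentanol; the pyranone ring is then converted into the carbocycle; the acyl group comes last.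
- Feature used: ring atoms C-1 to C-5 of the cyclohexadienone, with their three oxygens, are the same 1,3,5-tricarbonyl chain as C-6 to C-2 of a 6-alkyl-4-alkoxy-2-pyranone. The tertiary hydroxyl of the cyclopentane stands six atoms from the pyranone C-2 carbonyl (O, carbinol C, ring CH, CH2, C-3, C-2), so it can open the lactone as a temporary cis-fused δ-lactone and leave again.
- Stereochemistry: the isopropenyl-bearing carbon is set by rhodium/(R)-BINAP catalysis; the two other cyclopentane centres follow by substrate control (trans protonation, methyl addition anti to the side chain); the quaternary ring carbon is relayed from the carbinol carbon through the temporary lactone in the key step; the acyl stereocentre is bought.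

Key step: step 7

Remark: pyranone 4 is racemic at its side-chain methine; this carbon becomes a planar enolate carbon in step 7, so 9, 10 and 11 are carried as pairs of epimers at that carbon only.

Step 1
Reactants: 1 4-hydroxy-6-methyl-2H-pyran-2-one; 2 1-bromo-3-methylbut-2-ene
Product: 3 4-hydroxy-6-(4-methylpent-3-en-1-yl)-2H-pyran-2-one
Conditions: LiN(iPr)2 (2.2 equiv), THF, −78 °C; 2 (1.05 equiv), −78 → 0 °C; aq. HCl work-up
Reagents that add atoms: none
Why: Deprotonation of the OH and then of the 6-methyl group gives the vinylogous dianion, which should be alkylated at its more basic lateral carbon (γ-alkylation of a β-dicarbonyl dianion).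

Step 2
Reactants: 3 4-hydroxy-6-(4-methylpent-3-en-1-yl)-2H-pyran-2-one
Product: 4 4-hydroxy-6-(5-methylhex-4-en-2-yl)-2H-pyran-2-one (racemic)
Conditions: LiN(iPr)2 (2.2 equiv), THF, −78 °C; MeI (1.1 equiv), −78 → −20 °C; aq. HCl work-up
Reagents that add atoms: iodomethane, CI
Why: The same lateral dianion alkylation, now at the secondary carbon, should install the methyl group; the new stereocentre is formed as a racemate, which does not matter because it is erased in step 7.

Step 3
Reactants: 5 cyclopent-2-en-1-one
Product: 7 (2R,3R)-2-[(dimethylamino)methyl]-3-(prop-1-en-2-yl)cyclopentan-1-one, via silyl enol ether 6 (not isolated)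
Conditions: CH2=C(CH3)MgBr (1.6 equiv), ZnCl2 (1.6 equiv), THF, 0 °C; 5, [RhCl(C2H4)2]2 (1.5 mol %), (R)-BINAP (3.3 mol %), Me3SiCl (1.6 equiv), THF, 20 °C; then CH2=NMe2+ I− (1.2 equiv), CH2Cl2, 23 °C; cold 1 M NaOH work-up
Reagents that add atoms: isopropenylzinc chloride, C=C(C)[Zn]Cl (made in the flask from isopropenylmagnesium bromide, C=C(C)[Mg]Br, and ZnCl2); N,N-dimethylmethylideneammonium iodide, C=[N+](C)C.[I-]; chlorotrimethylsilane, C[Si](C)(C)Cl (its silicon group is carried only by intermediate 6)
Why: Rhodium/BINAP-catalysed asymmetric 1,4-addition of an organozinc chloride with silyl trapping (Hayashi–Miyaura type) should set C-3 under catalyst control, (R)-BINAP giving the (R)-ketone series by analogy with aryl nucleophiles, and the regiodefined silyl enol ether then undergoes a Mukaiyama–Mannich reaction anti to the isopropenyl group to give the trans β-amino ketone.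

Step 4
Reactants: 7 (2R,3R)-2-[(dimethylamino)methyl]-3-(prop-1-en-2-yl)cyclopentan-1-one; 4 4-hydroxy-6-(5-methylhex-4-en-2-yl)-2H-pyran-2-one
Product: 9 4-hydroxy-6-(5-methylhex-4-en-2-yl)-3-{[(1S,5R)-2-oxo-5-(prop-1-en-2-yl)cyclopentyl]methyl}-2H-pyran-2-one, via methylidene ketone 8 (not isolated)
Conditions: toluene, 90 °C, slow N2 sweep
Reagents that add atoms: none
Why: The acidic pyranone protonates the Mannich base, which eliminates dimethylamine to enone 8, and the nucleophilic C-3 of the 4-hydroxy-2-pyranone traps it at once by Michael addition (Mannich base as enone surrogate) before it can isomerise to the endocyclic enone; the carbon next to the ketone is set trans to the isopropenyl group by thermodynamic protonation.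

Step 5
Reactants: 9 4-hydroxy-6-(5-methylhex-4-en-2-yl)-3-{[(1S,5R)-2-oxo-5-(prop-1-en-2-yl)cyclopentyl]methyl}-2H-pyran-2-one
Product: 10 4-hydroxy-3-{[(1S,2R,5R)-2-hydroxy-2-methyl-5-(prop-1-en-2-yl)cyclopentyl]methyl}-6-(5-methylhex-4-en-2-yl)-2H-pyran-2-one
Conditions: CeCl3 (3 equiv), MeMgBr (4 equiv), THF, −78 → 0 °C; 0.5 M HCl work-up
Reagents that add atoms: methylmagnesium bromide, C[Mg]Br
Why: The first equivalent turns the acidic pyranone into its inert magnesium salt, and the organocerium reagent then adds to the ketone (1,2-addition, CeCl3 suppressing enolisation) from the face anti to the neighbouring side chain, as nucleophiles do with trans-2,3-disubstituted cyclopentanones, so the new hydroxyl is cis to the CH2 arm and the methyl group trans.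

Step 6
Reactants: 10 4-hydroxy-3-{[(1S,2R,5R)-2-hydroxy-2-methyl-5-(prop-1-en-2-yl)cyclopentyl]methyl}-6-(5-methylhex-4-en-2-yl)-2H-pyran-2-one
Product: 11 3-{[(1S,2R,5R)-2-hydroxy-2-methyl-5-(prop-1-en-2-yl)cyclopentyl]methyl}-6-(5-methylhex-4-en-2-yl)-4-(prop-2-en-1-yloxy)-2H-pyran-2-one
Conditions: K2CO3 (1.5 equiv), allyl bromide (1.2 equiv), acetone, 40 °C
Reagents that add atoms: allyl bromide (3-bromoprop-1-ene), C=CCBr
Why: Williamson-type O-alkylation of the vinylogous acid should occur at the 4-oxygen of the pyranone anion while the neutral tertiary alcohol stays free; the allyl group removes the acidic OH that would quench the alkoxide needed in step 7 and is a poor leaving group.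

Step 7
Reactants: 11 3-{[(1S,2R,5R)-2-hydroxy-2-methyl-5-(prop-1-en-2-yl)cyclopentyl]methyl}-6-(5-methylhex-4-en-2-yl)-4-(prop-2-en-1-yloxy)-2H-pyran-2-one
Product: 13 (6R)-5-hydroxy-4-{[(1S,2R,5R)-2-hydroxy-2-methyl-5-(prop-1-en-2-yl)cyclopentyl]methyl}-6-methyl-6-(3-methylbut-2-en-1-yl)-3-(prop-2-en-1-yloxy)cyclohexa-2,4-dien-1-one, via potassium lactone dienolate 12 (not isolated)
Conditions: KN(SiMe3)2 (1.1 equiv), THF, −40 → 23 °C; t-BuOH (0.3 equiv); then 0.5 M HCl, 0 °C
Reagents that add atoms: none
Why: Proposed new method: the potassium alkoxide of the tertiary alcohol adds to the pyranone C-2 carbonyl, six atoms away, and the ring opens to the cis-fused δ-lactone dienolate 12 (6-exo-trig closure of the temporary lactone ring); proton transfer then moves the charge to the side-chain methine, whose tetrasubstituted enolate attacks the lactone carbonyl and expels the same alkoxide (Dieckmann closure of the carbocycle, 6-(enolendo)-exo-trig), and the released alkoxide is protonated by the new vinylogous acid, which makes the sequence irreversible. The closest known reaction types are the alkoxide-induced ring opening of 4-alkoxy-2-pyranones followed by Claisen recyclisation to phloroglucinol ethers (biomimetic polyketide cyclisation) and the Dieckmann cyclisation of δ-keto esters to cyclohexane-1,3-diones; new here is that an internal tertiary alkoxide is the relay and that a quaternary carbon is formed. The only new stereocentre, the quaternary C-6, is controlled by the temporary lactone, whose leaving oxygen sits on the stereogenic C-7a: the closure should pass through a chair lactone trans-fused to the forming ring (angular methyl equatorial, C-3 hydrogen and ring-fusion hydrogen axial), so the enolate bonds to the convex face of the lactone carbonyl, and there the larger prenyl group takes the equatorial site and the methyl group the axial site, which corresponds to 6R. Because the enolate geometries and the C-3 epimers of the lactone interconvert by proton transfer, the outcome is set by these closure transition states alone (Curtin–Hammett), and the side-chain stereocentre of 11 is irrelevant. The step needs alkoxide attack at C-2 rather than addition–elimination at C-4, and C- rather than O-acylation of the enolate; the first is secured by the hard carbonyl site and the poor allyloxide leaving group, the second because O-acylation only leads back to the pyranone whereas C-acylation ends in a stabilised anion.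

Step 8
Reactants: 13 (6R)-5-hydroxy-4-{[(1S,2R,5R)-2-hydroxy-2-methyl-5-(prop-1-en-2-yl)cyclopentyl]methyl}-6-methyl-6-(3-methylbut-2-en-1-yl)-3-(prop-2-en-1-yloxy)cyclohexa-2,4-dien-1-one
Product: 14 (6R)-3,5-dihydroxy-4-{[(1S,2R,5R)-2-hydroxy-2-methyl-5-(prop-1-en-2-yl)cyclopentyl]methyl}-6-methyl-6-(3-methylbut-2-en-1-yl)cyclohexa-2,4-dien-1-one
Conditions: Pd(PPh3)4 (5 mol %), morpholine (5 equiv), THF, 23 °C; dilute HCl wash
Reagents that add atoms: none
Why: Zerovalent palladium ionises the allyl vinylogous ester to a π-allyl complex and the stabilised dienolate, and morpholine captures the allyl group (Tsuji–Trost deallylation), which should leave the tertiary alcohol, the alkenes and the quaternary centre untouched.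

Step 9
Reactants: 14 (6R)-3,5-dihydroxy-4-{[(1S,2R,5R)-2-hydroxy-2-methyl-5-(prop-1-en-2-yl)cyclopentyl]methyl}-6-methyl-6-(3-methylbut-2-en-1-yl)cyclohexa-2,4-dien-1-one; 15 (S)-2-methylbutanoic acid
Product: 16 (6R)-3,5-dihydroxy-4-{[(1S,2R,5R)-2-hydroxy-2-methyl-5-(prop-1-en-2-yl)cyclopentyl]methyl}-6-methyl-6-(3-methylbut-2-en-1-yl)-2-[(2S)-2-methylbutanoyl]cyclohexa-2,4-dien-1-one
Conditions: DCC (1.2 equiv), DMAP (1.2 equiv), CH2Cl2, 0 → 23 °C
Reagents that add atoms: none
Why: Carbodiimide coupling gives the enol ester and DMAP relays the acyl group from oxygen to the only unsubstituted carbon between two carbonyl groups (O-acylation then O→C acyl migration, a Fries-type rearrangement of cyclic 1,3-diones), the C-acyl triketone being the thermodynamic product; the acid is activated without strong base, so its bought α-stereocentre should be kept.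

**Compound list**
1 | 4-hydroxy-6-methyl-2H-pyran-2-one | CC1=CC(O)=CC(=O)O1 | starting material
2 | 1-bromo-3-methylbut-2-ene (prenyl bromide) | CC(C)=CCBr | starting material
3 | 4-hydroxy-6-(4-methylpent-3-en-1-yl)-2H-pyran-2-one | CC(C)=CCCC1=CC(O)=CC(=O)O1 | intermediate
4 | 4-hydroxy-6-(5-methylhex-4-en-2-yl)-2H-pyran-2-one, racemic | CC(CC=C(C)C)C1=CC(O)=CC(=O)O1 | intermediate
5 | cyclopent-2-en-1-one | O=C1C=CCC1 | starting material
6 | (R)-trimethyl{[3-(prop-1-en-2-yl)cyclopent-1-en-1-yl]oxy}silane | C=C(C)[C@@H]1CCC(O[Si](C)(C)C)=C1 | intermediate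
7 | (2R,3R)-2-[(dimethylamino)methyl]-3-(prop-1-en-2-yl)cyclopentan-1-one | C=C(C)[C@@H]1CCC(=O)[C@H]1CN(C)C | intermediate
8 | (S)-2-methylidene-3-(prop-1-en-2-yl)cyclopentan-1-one | C=C(C)[C@@H]1CCC(=O)C1=C | intermediate
9 | 4-hydroxy-6-(5-methylhex-4-en-2-yl)-3-{[(1S,5R)-2-oxo-5-(prop-1-en-2-yl)cyclopentyl]methyl}-2H-pyran-2-one (both epimers at the side-chain methine) | C=C(C)[C@@H]1CCC(=O)[C@H]1CC1=C(O)C=C(C(C)CC=C(C)C)OC1=O | intermediate
10 | 4-hydroxy-3-{[(1S,2R,5R)-2-hydroxy-2-methyl-5-(prop-1-en-2-yl)cyclopentyl]methyl}-6-(5-methylhex-4-en-2-yl)-2H-pyran-2-one | C=C(C)[C@@H]1CC[C@@](C)(O)[C@H]1CC1=C(O)C=C(C(C)CC=C(C)C)OC1=O | intermediate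
11 | 3-{[(1S,2R,5R)-2-hydroxy-2-methyl-5-(prop-1-en-2-yl)cyclopentyl]methyl}-6-(5-methylhex-4-en-2-yl)-4-(prop-2-en-1-yloxy)-2H-pyran-2-one | C=C(C)[C@@H]1CC[C@@](C)(O)[C@H]1CC1=C(OCC=C)C=C(C(C)CC=C(C)C)OC1=O | intermediate
12 | potassium dienolate of the cis-fused lactone (4aS,5R,7aR)-7a-methyl-5-(prop-1-en-2-yl)hexahydrocyclopenta[b]pyran-2(3H)-one carrying at C-3 a 4,7-dimethyl-3-oxido-1-(prop-2-en-1-yloxy)octa-2,6-dien-1-ylidene group | C=C(C)[C@@H]1CC[C@@]2(C)OC(=O)/C(=C(/OCC=C)\C=C(/[O-])C(C)CC=C(C)C)C[C@@H]12.[K+] | intermediate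
13 | (6R)-5-hydroxy-4-{[(1S,2R,5R)-2-hydroxy-2-methyl-5-(prop-1-en-2-yl)cyclopentyl]methyl}-6-methyl-6-(3-methylbut-2-en-1-yl)-3-(prop-2-en-1-yloxy)cyclohexa-2,4-dien-1-one | C=C(C)[C@@H]1CC[C@@](C)(O)[C@H]1CC1=C(O)[C@@](C)(CC=C(C)C)C(=O)C=C1OCC=C | intermediate
14 | (6R)-3,5-dihydroxy-4-{[(1S,2R,5R)-2-hydroxy-2-methyl-5-(prop-1-en-2-yl)cyclopentyl]methyl}-6-methyl-6-(3-methylbut-2-en-1-yl)cyclohexa-2,4-dien-1-one | C=C(C)[C@@H]1CC[C@@](C)(O)[C@H]1CC1=C(O)[C@@](C)(CC=C(C)C)C(=O)C=C1O | intermediate
15 | (S)-2-methylbutanoic acid | CC[C@H](C)C(=O)O | starting material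
16 | (6R)-3,5-dihydroxy-4-{[(1S,2R,5R)-2-hydroxy-2-methyl-5-(prop-1-en-2-yl)cyclopentyl]methyl}-6-methyl-6-(3-methylbut-2-en-1-yl)-2-[(2S)-2-methylbutanoyl]cyclohexa-2,4-dien-1-one | C=C(C)[C@@H]1CC[C@@](C)(O)[C@H]1CC1=C(O)[C@@](C)(CC=C(C)C)C(=O)C(C(=O)[C@@H](C)CC)=C1O | target

Total steps: 9. Longest linear sequence: 8 steps (1, 2, 4, 5, 6, 7, 8, 9).

**Steps most likely to fail**

Step 7 (proposed new method). The tethered alkoxide may displace the allyloxy group at C-4 by addition–elimination and form a cyclic enol ether instead of opening the ring. The ring-opened dienolate may relactonise to the pyranone faster than its methine enolate attacks the lactone. The closure may also discriminate the two faces poorly, or place methyl and prenyl without preference; this is the least secure stereochemical element of the plan. Fallback (known chemistry, no relay, stereocentre by separation): from 11, the tertiary alcohol is silylated (Et3SiOTf, 2,6-lutidine, CH2Cl2) to the triethylsilyl ether F1. NaOMe in MeOH opens the pyranone at C-2 (methanolysis of a 4-alkoxy-2-pyranone) to the ring-opened methyl ester F2. Mg(OMe)2 in hot MeOH, or NaH in THF, closes F2 by Claisen (Dieckmann) condensation to the silyl-protected dienone F3 together with its C-6 epimer F4, which are separated by chromatography. Bu4NF then removes the silyl group from F3 and the route is rejoined at 13.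

Step 3. Slow transfer of the alkenyl group from zinc to rhodium may let the uncatalysed, racemic addition compete and lower the enantiomeric purity, and the silyl enol ether may hydrolyse before the Mannich step. Fallback (resolution instead of catalysis): from 5, CuBr·SMe2-catalysed addition of CH2=C(CH3)MgBr in the presence of Me3SiCl gives the racemic silyl enol ether F5. The iminium salt converts it into the racemic trans Mannich base F6. This amine is resolved by crystallisation of its di-p-toluoyltartrate salt F7, formed with whichever enantiomer of O,O′-di-p-toluoyltartaric acid gives the less soluble salt of the 2R,3R amine. Basification returns the route at 7.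

Step 2. The dianion may be methylated on oxygen or at C-3, deprotonation at the secondary lateral carbon may be incomplete, and a second methylation may follow. Fallback (ring built after the side chain): from 2, alkylation of the lithium enolate of methyl propanoate gives methyl 2,5-dimethylhex-4-enoate F8. Its Claisen condensation with the dianion of methyl acetoacetate (NaH, then n-BuLi, THF) gives methyl 6,9-dimethyl-3,5-dioxodec-8-enoate F9. DBU in hot toluene closes F9 by lactonisation to pyranone 4, where the route is rejoined.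

**Further compounds**
F1 | step 7 | 3-{[(1S,2R,5R)-2-methyl-5-(prop-1-en-2-yl)-2-(triethylsilyloxy)cyclopentyl]methyl}-6-(5-methylhex-4-en-2-yl)-4-(prop-2-en-1-yloxy)-2H-pyran-2-one | C=C(C)[C@@H]1CC[C@@](C)(O[Si](CC)(CC)CC)[C@H]1CC1=C(OCC=C)C=C(C(C)CC=C(C)C)OC1=O
F2 | step 7 | methyl (2E)-6,9-dimethyl-2-{[(1S,2R,5R)-2-methyl-5-(prop-1-en-2-yl)-2-(triethylsilyloxy)cyclopentyl]methyl}-5-oxo-3-(prop-2-en-1-yloxy)deca-2,8-dienoate | C=C(C)[C@@H]1CC[C@@](C)(O[Si](CC)(CC)CC)[C@H]1C/C(C(=O)OC)=C(\OCC=C)CC(=O)C(C)CC=C(C)C
F3 | step 7 | (6R)-5-hydroxy-6-methyl-6-(3-methylbut-2-en-1-yl)-4-{[(1S,2R,5R)-2-methyl-5-(prop-1-en-2-yl)-2-(triethylsilyloxy)cyclopentyl]methyl}-3-(prop-2-en-1-yloxy)cyclohexa-2,4-dien-1-one | C=C(C)[C@@H]1CC[C@@](C)(O[Si](CC)(CC)CC)[C@H]1CC1=C(O)[C@@](C)(CC=C(C)C)C(=O)C=C1OCC=C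
F4 | step 7 | (6S)-5-hydroxy-6-methyl-6-(3-methylbut-2-en-1-yl)-4-{[(1S,2R,5R)-2-methyl-5-(prop-1-en-2-yl)-2-(triethylsilyloxy)cyclopentyl]methyl}-3-(prop-2-en-1-yloxy)cyclohexa-2,4-dien-1-one | C=C(C)[C@@H]1CC[C@@](C)(O[Si](CC)(CC)CC)[C@H]1CC1=C(O)[C@](C)(CC=C(C)C)C(=O)C=C1OCC=C
F5 | step 3 | racemic trimethyl{[3-(prop-1-en-2-yl)cyclopent-1-en-1-yl]oxy}silane | C=C(C)C1CCC(O[Si](C)(C)C)=C1
F6 | step 3 | racemic trans-2-[(dimethylamino)methyl]-3-(prop-1-en-2-yl)cyclopentan-1-one | C=C(C)C1CCC(=O)C1CN(C)C
F7 | step 3 | (2R,3R)-2-[(dimethylammonio)methyl]-3-(prop-1-en-2-yl)cyclopentan-1-one hydrogen O,O′-di-p-toluoyltartrate (one tartrate enantiomer, its configuration not encoded in the SMILES) | C=C(C)[C@@H]1CCC(=O)[C@H]1C[NH+](C)C.OC(=O)C(OC(=O)c1ccc(C)cc1)C(OC(=O)c1ccc(C)cc1)C([O-])=O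
F8 | step 2 | methyl 2,5-dimethylhex-4-enoate | COC(=O)C(C)CC=C(C)C
F9 | step 2 | methyl 6,9-dimethyl-3,5-dioxodec-8-enoate | COC(=O)CC(=O)CC(=O)C(C)CC=C(C)C
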